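The readings come from a simulation on assumed constants.

Start at the late end of the runs: a flask that has stopped moving can be counted without any rate. At 50.0 h the alpha run still stands at 36.6 % target and 62.5 % electrophile, just as it did at 10.0 h.

common to all: electrophile 20 mM
- beta: nucleophile 0.12 equiv; free base 1.2 equiv; run made earlier
- alpha: nucleophile 0.38 equiv; free base 1.2 equiv; run made earlier
- zeta: nucleophile 1.7 equiv; free base 1.2 equiv; run made earlier
- west: nucleophile 0.100 equiv; free base 1.20 equiv; time 2.0 d
- east: nucleophile 0.200 equiv; free base 1.20 equiv; time 2.0 d
- south: nucleophile 0.400 equiv; free base 1.20 equiv; time 2.0 d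
- north-east: nucleophile 0.800 equiv; free base 1.20 equiv; time 2.0 d
- north-west: nucleophile 1.50 equiv; free base 1.20 equiv; time 2.0 d

- beta (time / h: target / %, electrophile / %): 10.0: 11.6, 88.1; 20.0: 12.4, 88.6; 30.0: 12.0, 88.3; 40.0: 11.5, 88.1; 50.0: 11.8, 87.4
- alpha (time / h: target / %, electrophile / %): 10.0: 36.9, 62.7; 20.0: 36.5, 62.2; 30.0: 36.8, 63.0; 40.0: 37.3, 62.3; 50.0: 36.6, 62.5
- zeta (time / h: target / %, electrophile / %): 4.00: 74.8, 0.5; 12.0: 55.9, 0.2; 20.0: 45.4, 0; 30.0: 41.3, 0.5; 50.0: 34.8, 0.8

(scatter of a reading: 0.5 percentage points)

- what may be going on: nucleophile + acid set free <-> protonated nucleophile; nucleophile + target -> over-reaction product; acid set free + free base <-> salt of the base; electrophile + nucleophile -> acid set free + target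
- "hardly changes" means that all values lie within two and a half points (for a concentration: within two and a half percent of the largest)

1. amount of target at the end, in percent of the electrophile charged for west, east, south, north-east, north-west, in this order
2. how the row runs (rises all the way / rises, then falls / falls, then rises / hardly changes / falls all the way)

So keep the account of the nucleophile, the limiting reagent in alpha. In fractions of the electrophile charged, let n be the equivalents of nucleophile, E the electrophile left, T the target, O the over-reaction product and N the nucleophile left, free or protonated. Each target holds one nucleophile and each over-reaction product holds two: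

E + T + O = 1

T + 2O + N = n

T = F − 2E + N, with F = 2 − n

Call F the account figure. For alpha, with N taken as zero, this gives 37.0 %, close to the reading.

Now turn the question round. For the row to rise all the way, north-west has to end above north-east. The account figure of north-west is 50.0 %. In zeta the electrophile was down to 0.5 % by 4.00 h, so expect E near zero in north-west, which leaves T = F + N. If north-east keeps close to its charge of 0.800 equiv, north-west needs N of about 30 percentage points at the end, out of an excess of 50.0 %.

Zeta shows how far that is. Its account figure is 30.0 %, so its reading of 34.8 % at 50.0 h leaves N of about 4.8 points, which is less than that need, from an excess of 70.0 %. I therefore expect the row to turn down, with north-west near 54.8 % if it ends with about the same N as zeta.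

The forecast, lower than mine for north-west, reads 10 %, 20 %, 39.7 %, 78 % and 52 %, so rises, then falls, on the ground that “With no nucleophile left, the target is stable”.

The flask gives 9.92 %, 19.7 %, 38.5 %, 70.9 % and 51.6 %: rises, then falls.

    nucleophile + acid set free ⇌ protonated nucleophile, settled at all times (K = 630 M⁻¹)
    nucleophile + target → over-reaction product (k = 6.60 M⁻¹ h⁻¹)
    acid set free + free base ⇌ salt of the base, settled at all times (K = 17000 M⁻¹)
    electrophile + nucleophile → acid set free + target (k = 91.0 M⁻¹ h⁻¹)

North-west ends 1.6 points above its account figure, with 0.924 % of its nucleophile still free and 0.0468 mM protonated nucleophile at 2.00 d. Part of the reason for the turn is the over-reaction: from north-east to north-west the target changes by −19 points, and by 20 points in the runs without that step. In north-east, where 0 % of the nucleophile is left, the account figure 120 % and 24.5 % electrophile give 71.0 %, against 70.9 % in the flask.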